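**Strategy**

Everything rests on forming the C3–C3a bond of the furo[3,4-c]furan last, closing the tetrahydrofuran that carries the phenolic aryl group onto a preformed 2,3-dihydrofuran, which becomes the second ring. One operation, a decarboxylative radical cyclisation with nickel arylation, makes this bond (5-exo addition of an O-CH2 radical to the enol ether) and then arylates the new C4 radical with the trimethoxyphenyl unit. The step exploits the cis-fused 3,7-dioxabicyclo[3.3.0]octane core: the ring fusion C3a–C6a can only close cis, and the convex face sends the C4 aryl group exo. The precursor is an aryl(dihydrofuran-3-yl)methoxyacetic acid with both stereocentres set by an iridium-catalysed anti-(hydroxymethyl)allylation.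

Key step: step 5

Locants: C1 (carbon bearing the phenolic aryl group), O2, C3, C3a, C4 (carbon bearing the trimethoxyphenyl group), O5, C6, C6a.

Assumption: 3-(benzyloxy)-4,5-dimethoxybenzaldehyde is taken as commercially available; it is otherwise one O-benzylation from commercial 3-hydroxy-4,5-dimethoxybenzaldehyde.

Assumption: the (S)-SEGPHOS-modified iridium catalyst is taken to give the (1S,2R) diol; if the sense of induction is the opposite, the (R)-ligand is used with no other change.

**Route**

Step 1
Reactants: 1 3-(benzyloxy)-4,5-dimethoxybenzaldehyde; 2 4-ethenyl-1,3-dioxolan-2-one (vinyl ethylene carbonate, racemic)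
Product: 3 (1S,2R)-1-[3-(benzyloxy)-4,5-dimethoxyphenyl]-2-ethenylpropane-1,3-diol
Conditions: [Ir(cod)Cl]2 (cat.), (S)-SEGPHOS, 4-cyano-3-nitrobenzoic acid, K3PO4 (cat.), i-PrOH (2 equiv), THF, 60 °C
Reagents that add atoms: none
Why: Iridium-catalysed transfer-hydrogenative carbonyl (hydroxymethyl)allylation: the carbonate ionises with loss of CO2 to an (E)-sigma-allyl iridium species that adds to the aldehyde through a closed chair transition state, so the anti relationship of the two new stereocentres (future C1 and C6a) follows from the allyl geometry and their absolute sense from the chiral bisphosphine.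

Step 2
Reactants: 3 (1S,2R)-1-[3-(benzyloxy)-4,5-dimethoxyphenyl]-2-ethenylpropane-1,3-diol
Product: 4 (1S,2R)-1-[3-(benzyloxy)-4,5-dimethoxyphenyl]-2-[(ethenyloxy)methyl]but-3-en-1-ol
Conditions: Pd(O2CCF3)2 (cat.), 4,7-diphenyl-1,10-phenanthroline, Et3N (cat.), butyl vinyl ether (solvent), rt, stopped at mono-vinylation
Reagents that add atoms: butyl vinyl ether, C=COCCCC
Why: Palladium-catalysed transfer vinylation (trans-etherification) should be much faster at the unhindered primary hydroxyl than at the benzylic secondary one next to a branched carbon, and no stereocentre is touched.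

Step 3
Reactants: 4 (1S,2R)-1-[3-(benzyloxy)-4,5-dimethoxyphenyl]-2-[(ethenyloxy)methyl]but-3-en-1-ol
Product: 5 (S)-[3-(benzyloxy)-4,5-dimethoxyphenyl][(3R)-2,3-dihydrofuran-3-yl]methanol
Conditions: second-generation Grubbs catalyst RuCl2(=CHPh)(H2IMes)(PCy3) (cat.), toluene, 70 °C, high dilution
Reagents that add atoms: none
Why: Ring-closing metathesis of a homoallyl vinyl ether should give the five-membered cyclic enol ether with loss of ethene; the free secondary alcohol is tolerated and neither stereocentre is involved.

Step 4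
Reactants: 5 (S)-[3-(benzyloxy)-4,5-dimethoxyphenyl][(3R)-2,3-dihydrofuran-3-yl]methanol
Product: 6 2-{(S)-[3-(benzyloxy)-4,5-dimethoxyphenyl][(3R)-2,3-dihydrofuran-3-yl]methoxy}acetic acid
Conditions: NaH (3 equiv), BrCH2CO2H, THF, 0 °C to rt; pH 4 buffer work-up at 0 °C, acid used at once
Reagents that add atoms: bromoacetic acid, OC(=O)CBr
Why: Williamson ether synthesis: the sodium alkoxide displaces bromide from sodium bromoacetate (SN2), the basic medium leaves the acid-labile enol ether intact, and the carbinol configuration is not affected.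

Step 5
Reactants: 6 2-{(S)-[3-(benzyloxy)-4,5-dimethoxyphenyl][(3R)-2,3-dihydrofuran-3-yl]methoxy}acetic acid; 7 5-iodo-1,2,3-trimethoxybenzene
Product: 10 (1S,3aR,4S,6aR)-1-[3-(benzyloxy)-4,5-dimethoxyphenyl]-4-(3,4,5-trimethoxyphenyl)tetrahydro-1H,3H-furo[3,4-c]furan, via alkoxymethyl radical 8 (not isolated), via bicyclic alpha-oxy radical 9 (not isolated)
Conditions: Ir[dF(CF3)ppy]2(dtbbpy)PF6 (cat.), NiCl2·glyme (low loading), dtbbpy, Cs2CO3, DMF (dilute), blue LEDs, rt
Reagents that add atoms: none
Why: The caesium carboxylate of 6 is oxidised by the photoexcited iridium complex and loses CO2 to give radical 8, which adds to the enol-ether carbon remote from oxygen (the future C3a), forming the C3–C3a bond and closing the aryl-bearing tetrahydrofuran; the resulting alpha-oxy radical 9 at the future C4 is captured by the arylnickel species formed from 7 and zerovalent nickel, and reductive elimination from trivalent nickel forges the C4–aryl bond. The closest known reaction types are the iridium/nickel decarboxylative arylation of alpha-oxy carboxylic acids and nickel-catalysed radical cyclisation/arylation of alkene-tethered radical precursors. The ring closes in the 5-exo-trig mode, which leaves the radical stabilised next to the ring oxygen, whereas 6-endo attack would give an unstabilised radical in a strained bridged ring. C3a is controlled by the existing dihydrofuran ring, since the tether on C6a can reach the alkene only from its own face and the bicycle must be cis-fused; nickel then approaches 9 on the convex face, anti to C3, which should place the trimethoxyphenyl group exo (4S), while the exo C1 aryl group comes unchanged from 3. The step needs cyclisation to outrun direct nickel capture of 8, which the fast 5-exo closure of a 2-oxahex-5-enyl radical against a low nickel concentration at high dilution should secure.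

Step 6
Reactants: 10 (1S,3aR,4S,6aR)-1-[3-(benzyloxy)-4,5-dimethoxyphenyl]-4-(3,4,5-trimethoxyphenyl)tetrahydro-1H,3H-furo[3,4-c]furan
Product: 11 5-[(1S,3aR,4S,6aR)-4-(3,4,5-trimethoxyphenyl)tetrahydro-1H,3H-furo[3,4-c]furan-1-yl]-2,3-dimethoxyphenol
Conditions: H2 (1 atm), Pd/C, EtOAc, rt, stopped when 10 is consumed
Reagents that add atoms: none
Why: Catalytic hydrogenolysis of the aryl benzyl ether should be much faster than cleavage of the two cyclic benzylic C–O bonds of the furofuran, and no stereocentre is affected.

**Compound list**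

1 | 3-(benzyloxy)-4,5-dimethoxybenzaldehyde | COc1cc(C=O)cc(OCc2ccccc2)c1OC | starting material
2 | 4-ethenyl-1,3-dioxolan-2-one (racemic) | C=CC1COC(=O)O1 | starting material
3 | (1S,2R)-1-[3-(benzyloxy)-4,5-dimethoxyphenyl]-2-ethenylpropane-1,3-diol | COc1cc(cc(OCc2ccccc2)c1OC)[C@@H](O)[C@@H](CO)C=C | intermediate
4 | (1S,2R)-1-[3-(benzyloxy)-4,5-dimethoxyphenyl]-2-[(ethenyloxy)methyl]but-3-en-1-ol | COc1cc(cc(OCc2ccccc2)c1OC)[C@@H](O)[C@@H](COC=C)C=C | intermediate
5 | (S)-[3-(benzyloxy)-4,5-dimethoxyphenyl][(3R)-2,3-dihydrofuran-3-yl]methanol | COc1cc(cc(OCc2ccccc2)c1OC)[C@@H](O)[C@H]1COC=C1 | intermediate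
6 | 2-{(S)-[3-(benzyloxy)-4,5-dimethoxyphenyl][(3R)-2,3-dihydrofuran-3-yl]methoxy}acetic acid | COc1cc(cc(OCc2ccccc2)c1OC)[C@@H](OCC(O)=O)[C@H]1COC=C1 | intermediate
7 | 5-iodo-1,2,3-trimethoxybenzene | COc1cc(I)cc(OC)c1OC | starting material
8 | alkoxymethyl radical formed from 6 by loss of CO2 | COc1cc(cc(OCc2ccccc2)c1OC)[C@@H](O[CH2])[C@H]1COC=C1 | intermediate
9 | cis-fused bicyclic alpha-oxy radical (radical at the future C4) | COc1cc(cc(OCc2ccccc2)c1OC)[C@H]1OC[C@H]2[C@@H]1CO[CH]2 | intermediate
10 | (1S,3aR,4S,6aR)-1-[3-(benzyloxy)-4,5-dimethoxyphenyl]-4-(3,4,5-trimethoxyphenyl)tetrahydro-1H,3H-furo[3,4-c]furan | COc1cc(cc(OCc2ccccc2)c1OC)[C@H]1OC[C@H]2[C@@H]1CO[C@@H]2c1cc(OC)c(OC)c(OC)c1 | intermediate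
11 | 5-[(1S,3aR,4S,6aR)-4-(3,4,5-trimethoxyphenyl)tetrahydro-1H,3H-furo[3,4-c]furan-1-yl]-2,3-dimethoxyphenol | COc1cc([C@H]2OC[C@H]3[C@@H]2CO[C@@H]3c2cc(OC)c(OC)c(OC)c2)cc(O)c1OC | target

**Step count and risks**

Total step count: 6. Longest linear sequence: 6 steps (from 1).

Steps most likely to fail:

Step 5. What may go wrong: nickel may capture radical 8 before it cyclises, which would arylate the O-CH2 carbon directly, or the alkylnickel formed from 9 may lose a beta-hydride. The fallback sets out from 6 and comes back at 10, separating ring closure from arylation. Acid 6 is esterified with N-hydroxyphthalimide (DIC, DMAP cat., CH2Cl2) to the redox-active ester F1. Irradiation with fac-Ir(ppy)3 in MeCN/water (blue LEDs) reduces the ester; after loss of CO2 and phthalimide the same 5-exo cyclisation follows without nickel. The alpha-oxy radical is then oxidised by the photocatalyst (radical-polar crossover) and water adds to the oxocarbenium ion to give the cis-fused lactol F2. Commercial (3,4,5-trimethoxyphenyl)magnesium bromide (THF, 0 °C) opens the lactol to the diol F3. MsCl/Et3N (CH2Cl2, 0 °C) then closes the second ring through the benzylic mesylate, the primary hydroxyl attacking on the exo face, to give 10.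

Step 2. What may go wrong: incomplete discrimination between the two hydroxyl groups, so that the secondary alcohol is vinylated as well. The fallback sets out from 3 and comes back at 5. The dibutylstannylene acetal of 3 (Bu2SnO, toluene, reflux) is alkylated at the primary oxygen with allyl bromide/CsF (DMF) to the allyl ether F4. [Ir(cod)(PMePh2)2]PF6 (activated with H2, THF, rt) isomerises the allyl ether to the prop-1-enyl ether F5. Ring-closing metathesis with the ruthenium catalyst of step 3 then releases propene and gives 5.

Step 4. What may go wrong: acid-catalysed hydration or oligomerisation of the cyclic enol ether while the free carboxylic acid is isolated. The fallback sets out from 5 and comes back at 10. The sodium alkoxide of 5 (NaH, THF) is alkylated with potassium (bromomethyl)trifluoroborate to the non-acidic potassium trifluoroborate F6. Under Ir[dF(CF3)ppy]2(bpy)PF6, NiCl2·glyme, dtbbpy, K2HPO4, dioxane and blue light, single-electron oxidation of F6 gives radical 8 directly, and the cyclisation/arylation cascade with 7 leads to 10.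

Further compounds
F1 | step 5 | 1,3-dioxoisoindolin-2-yl 2-{(S)-[3-(benzyloxy)-4,5-dimethoxyphenyl][(3R)-2,3-dihydrofuran-3-yl]methoxy}acetate | COc1cc(cc(OCc2ccccc2)c1OC)[C@@H](OCC(=O)ON1C(=O)c2ccccc2C1=O)[C@H]1COC=C1
F2 | step 5 | (3aR,4S,6aR)-4-[3-(benzyloxy)-4,5-dimethoxyphenyl]tetrahydro-1H,3H-furo[3,4-c]furan-1-ol (anomeric mixture) | COc1cc(cc(OCc2ccccc2)c1OC)[C@H]1OC[C@H]2[C@@H]1COC2O
F3 | step 5 | {(2S,3R,4R)-2-[3-(benzyloxy)-4,5-dimethoxyphenyl]-4-[hydroxy(3,4,5-trimethoxyphenyl)methyl]tetrahydrofuran-3-yl}methanol (carbinol epimers) | COc1cc(cc(OCc2ccccc2)c1OC)[C@H]1OC[C@@H]([C@@H]1CO)C(O)c1cc(OC)c(OC)c(OC)c1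
F4 | step 2 | (1S,2R)-1-[3-(benzyloxy)-4,5-dimethoxyphenyl]-2-[(prop-2-en-1-yloxy)methyl]but-3-en-1-ol | COc1cc(cc(OCc2ccccc2)c1OC)[C@@H](O)[C@@H](COCC=C)C=C
F5 | step 2 | (1S,2R)-1-[3-(benzyloxy)-4,5-dimethoxyphenyl]-2-[(prop-1-en-1-yloxy)methyl]but-3-en-1-ol (E/Z mixture) | COc1cc(cc(OCc2ccccc2)c1OC)[C@@H](O)[C@@H](COC=CC)C=C
F6 | step 4 | potassium ({(S)-[3-(benzyloxy)-4,5-dimethoxyphenyl][(3R)-2,3-dihydrofuran-3-yl]methoxy}methyl)trifluoroborate | [K+].COc1cc(cc(OCc2ccccc2)c1OC)[C@@H](OC[B-](F)(F)F)[C@H]1COC=C1
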